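**Plan**

- Cuts: first the C6–CH2 bond (flavanone + chain), then ring C at C2–C3 and C4–C4a (aryl oxocarbenium ion + a two-carbon ketene equivalent), and the chain at its three aryl–CH2 bonds para to the phenol oxygens.
- Enabling feature: in ring A, C4a is the only free carbon ortho to O1, and the phenol oxygen of the C8 2-hydroxybenzyl group (ring D) faces O1 across a 2,2'-methylenebisphenol, so C2 with its phenyl can be stored as a benzylidene acetal bridging both oxygens in an eight-membered dioxocin.
- Helpers: two bromine atoms on ring D make its oxygen the leaving group and block that ring; benzyl ethers sit on O5 and O7; one hydrogenolysis removes all of them.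
- Forward: ring A phenol → C8 hydroxybenzylation → dioxocin → ring-opening annulation that builds ring C → hydrogenolysis → C6 hydroxybenzylation with the chain (rings E to H, built by iterative benzylic Suzuki–Miyaura couplings) → debenzylation.
- Stereochemistry: the single stereocentre C2 (S) is set in the annulation by the counter-anion of a chiral Brønsted acid and afterwards meets only neutral or Lewis acidic conditions.

Key step: step 3

Assumption: compounds 2, 7, 13, 15 and 20 are taken as catalogue chemicals, and because the sense of induction of the chiral acid cannot be predicted, the acid in step 3 is used as whichever enantiomer gives the (2S) product.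

**Route**

Step 1
Reactants: 1 3,5-bis(benzyloxy)phenol; 2 3,5-dibromo-2-hydroxybenzyl alcohol
Product: 4 3,5-bis(benzyloxy)-2-(3,5-dibromo-2-hydroxybenzyl)phenol, via o-quinone methide 3 (not isolated)
Conditions: ZnCl2 (1.5 equiv), 1 (2 equiv), 1,4-dioxane, 90 °C
Reagents that add atoms: none
Why: ZnCl2-assisted dehydration of 2 gives o-quinone methide 3, which the zinc phenoxide of 1 captures in a Friedel–Crafts-type conjugate addition at the carbon ortho to its free hydroxyl (chelated delivery; the para carbon lies between two benzyloxy groups), while the excess of 1 and the deactivated dibromophenol ring of the product limit over-alkylation.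

Step 2
Reactants: 4 3,5-bis(benzyloxy)-2-(3,5-dibromo-2-hydroxybenzyl)phenol; 5 α,α-dibromotoluene
Product: 6 9,11-bis(benzyloxy)-2,4-dibromo-6-phenyl-12H-dibenzo[d,g][1,3]dioxocin
Conditions: Cs2CO3 (3 equiv), DMF (0.02 M), 60 °C
Reagents that add atoms: none
Why: Twofold Williamson O-alkylation of the bis-phenoxide by the geminal dibromide closes the eight-membered benzylidene acetal that 2,2'-methylenebisphenols form readily, and the new acetal stereocentre (racemic) is of no consequence because it is erased in step 3.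

Step 3
Reactants: 6 9,11-bis(benzyloxy)-2,4-dibromo-6-phenyl-12H-dibenzo[d,g][1,3]dioxocin; 7 N-ethynyl-N-methylmethanesulfonamide
Product: 11 (2S)-5,7-bis(benzyloxy)-8-(3,5-dibromo-2-hydroxybenzyl)-2-phenylchroman-4-one, via aryl oxocarbenium ion 8 (not isolated), via keteniminium ion 9 (not isolated), via 4-sulfonamido-2H-chromene 10 (not isolated)
Conditions: 3,3'-bis(2,4,6-triisopropylphenyl)-1,1'-binaphthyl-2,2'-diyl N-triflylphosphoramide (10 mol %, whichever enantiomer delivers (2S)-11), 7 (1.5 equiv), 4 Å molecular sieves, toluene, −40 °C; then 2 M HCl, THF, 40 °C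
Reagents that add atoms: water, O
Why: Proposed new method: The chiral acid protonates the acetal at the oxygen of the dibrominated ring D, the eight-membered ring opens to aryl oxocarbenium ion 8 (O1 of ring A double-bonded to C2) paired with the chiral phosphoramidate, the β-carbon of ynamide 7 adds to C2 (C2–C3 bond) to give keteniminium ion 9, and C4a attacks its sp carbon (C4–C4a bond) before loss of the C4a proton returns the acid and leaves ene-sulfonamide 10, which aqueous acid hydrolyses to the ketone. The closest known reaction types are the oxa-Povarov formal [4+2] annulation of aryl oxocarbenium ions with alkenes, the keteniminium Friedel–Crafts cyclisation of ynamides and chiral Brønsted acid ion-pair catalysis of additions to oxocarbenium ions, and their combination on a cyclic diaryl acetal is new. Ring C closes by a 6-exo-dig Friedel–Crafts attack in which the C=N bond of the keteniminium is exocyclic and the C3=C4 bond becomes endocyclic, while the dioxocin ring is opened for good. The only new stereocentre, C2, is set in the C2–C3 bond formation by the chiral counter-anion, which is held over one face of the (E)-oxocarbenium ion by ion pairing and by a hydrogen bond to the released, still tethered phenol. The step needs cleavage of the C2–O bond to ring D and not to ring A, secured by the two bromine atoms that lower the pKa of the leaving phenol and destabilise the alternative oxocarbenium ion, and ring closure at a single carbon, secured because C4a is the only free position ortho to O1 and the ortho and para positions of ring D are blocked. It also needs the ynamide to outrun its own protonation by the acid and attack of the cation by a second ring A, which the low temperature, the moderate acidity of the phosphoramide and the excess of 7 should favour.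

Step 4
Reactants: 11 (2S)-5,7-bis(benzyloxy)-8-(3,5-dibromo-2-hydroxybenzyl)-2-phenylchroman-4-one
Product: 12 (2S)-5,7-dihydroxy-8-(2-hydroxybenzyl)-2-phenylchroman-4-one ((S)-chamanetin)
Conditions: H2 (1 atm), Pd/C (10 wt %), NaOAc (2.5 equiv), EtOAc/MeOH, rt
Reagents that add atoms: none
Why: Heterogeneous hydrogenolysis cleaves both benzyl ethers and, with NaOAc as HBr scavenger, both aryl C–Br bonds in one operation, while the aryl ketone and the cyclic benzylic C2–O1 bond should react more slowly, so that C2 keeps its configuration.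

Step 5
Reactants: 13 [4-(benzyloxy)-3-formylphenyl]boronic acid
Product: 14 [4-(benzyloxy)-3-(hydroxymethyl)phenyl]boronic acid
Conditions: NaBH4, MeOH, 0 °C
Reagents that add atoms: none
Why: Chemoselective borohydride reduction of the aldehyde, which leaves the boronic acid and the benzyl ether untouched.

Step 6
Reactants: 15 1-(benzyloxy)-2-(bromomethyl)benzene; 14 [4-(benzyloxy)-3-(hydroxymethyl)phenyl]boronic acid
Product: 16 {2-(benzyloxy)-5-[2-(benzyloxy)benzyl]phenyl}methanol
Conditions: Pd(PPh3)4 (3 mol %), K2CO3, DME/H2O, 80 °C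
Reagents that add atoms: none
Why: Suzuki–Miyaura sp3–sp2 coupling of a benzylic bromide with an arylboronic acid, in which the substitution pattern of the two partners fixes the link from the ortho carbon of ring H to the para carbon of ring G without any regiochemical question.

Step 7
Reactants: 16 {2-(benzyloxy)-5-[2-(benzyloxy)benzyl]phenyl}methanol
Product: 17 1-(benzyloxy)-4-[2-(benzyloxy)benzyl]-2-(bromomethyl)benzene
Conditions: PBr3, CH2Cl2, 0 °C
Reagents that add atoms: phosphorus tribromide, BrP(Br)Br
Why: Conversion of the primary benzylic alcohol into the bromide by PBr3 (SN2 on the phosphite ester), which re-arms the chain end for the next coupling.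

Step 8
Reactants: 17 1-(benzyloxy)-4-[2-(benzyloxy)benzyl]-2-(bromomethyl)benzene; 14 [4-(benzyloxy)-3-(hydroxymethyl)phenyl]boronic acid
Product: 18 (2-(benzyloxy)-5-{2-(benzyloxy)-5-[2-(benzyloxy)benzyl]benzyl}phenyl)methanol
Conditions: Pd(PPh3)4 (3 mol %), K2CO3, DME/H2O, 80 °C
Reagents that add atoms: none
Why: Second iteration of the benzylic Suzuki–Miyaura coupling with the same boronic acid, which adds ring F.

Step 9
Reactants: 18 (2-(benzyloxy)-5-{2-(benzyloxy)-5-[2-(benzyloxy)benzyl]benzyl}phenyl)methanol
Product: 19 1-(benzyloxy)-4-{2-(benzyloxy)-5-[2-(benzyloxy)benzyl]benzyl}-2-(bromomethyl)benzene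
Conditions: PBr3, CH2Cl2, 0 °C
Reagents that add atoms: phosphorus tribromide, BrP(Br)Br
Why: Second benzylic bromination with PBr3 under the conditions of step 7.

Step 10
Reactants: 19 1-(benzyloxy)-4-{2-(benzyloxy)-5-[2-(benzyloxy)benzyl]benzyl}-2-(bromomethyl)benzene; 20 2-hydroxy-5-(4,4,5,5-tetramethyl-1,3,2-dioxaborolan-2-yl)benzaldehyde
Product: 21 5-(2-(benzyloxy)-5-{2-(benzyloxy)-5-[2-(benzyloxy)benzyl]benzyl}benzyl)-2-hydroxybenzaldehyde
Conditions: Pd(PPh3)4 (3 mol %), K2CO3, toluene/EtOH/H2O, 70 °C
Reagents that add atoms: none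
Why: Third benzylic Suzuki–Miyaura coupling, now with a salicylaldehyde boronate so that ring E arrives with a free phenol and a one-carbon handle ortho to it, the fast oxidative addition of the benzylic bromide to zerovalent palladium being expected to outrun O-alkylation of the phenoxide.

Step 11
Reactants: 21 5-(2-(benzyloxy)-5-{2-(benzyloxy)-5-[2-(benzyloxy)benzyl]benzyl}benzyl)-2-hydroxybenzaldehyde
Product: 22 4-(2-(benzyloxy)-5-{2-(benzyloxy)-5-[2-(benzyloxy)benzyl]benzyl}benzyl)-2-(hydroxymethyl)phenol
Conditions: NaBH4, MeOH/THF, 0 °C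
Reagents that add atoms: none
Why: Borohydride reduction of the salicylaldehyde to the salicyl alcohol, the precursor of the o-quinone methide.

Step 12
Reactants: 12 (S)-chamanetin; 22 4-(2-(benzyloxy)-5-{2-(benzyloxy)-5-[2-(benzyloxy)benzyl]benzyl}benzyl)-2-(hydroxymethyl)phenol
Product: 24 tri-O-benzyl sarmentosumin C (benzyl ethers on rings F, G and H), via chain o-quinone methide 23 (not isolated)
Conditions: ZnCl2 (2 equiv), 22 (1.2 equiv), 1,4-dioxane, 80 °C
Reagents that add atoms: none
Why: ZnCl2-mediated dehydration of 22 gives o-quinone methide 23, which is attacked by C6 of 12, the only unsubstituted carbon of the phloroglucinol-type ring A and by far the most nucleophilic carbon present (the benzyl-protected rings F to H and the simple phenol ring D are much less activated), a biomimetic hydroxybenzylation with precedent on 5,7-dihydroxyflavanones that forms no bond at C2.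

Step 13
Reactants: 24 tri-O-benzyl sarmentosumin C
Product: 25 sarmentosumin C
Conditions: H2 (1 atm), Pd/C (10 wt %), EtOAc/THF, rt
Reagents that add atoms: none
Why: Hydrogenolysis of the three aryl benzyl ethers under neutral conditions releases the remaining phenols, the diarylmethane links and the flavanone being expected to survive at atmospheric pressure when the reaction is stopped after three equivalents of hydrogen.

**Compound list**

1 | 3,5-bis(benzyloxy)phenol | Oc1cc(OCc2ccccc2)cc(OCc2ccccc2)c1 | starting material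
2 | 3,5-dibromo-2-hydroxybenzyl alcohol | OCc1cc(Br)cc(Br)c1O | starting material
3 | 2,4-dibromo-6-methylidenecyclohexa-2,4-dien-1-one (o-quinone methide from 2) | C=C1C=C(Br)C=C(Br)C1=O | intermediate
4 | 3,5-bis(benzyloxy)-2-(3,5-dibromo-2-hydroxybenzyl)phenol | Oc1cc(OCc2ccccc2)cc(OCc2ccccc2)c1Cc1cc(Br)cc(Br)c1O | intermediate
5 | α,α-dibromotoluene (benzal bromide) | BrC(Br)c1ccccc1 | starting material
6 | 9,11-bis(benzyloxy)-2,4-dibromo-6-phenyl-12H-dibenzo[d,g][1,3]dioxocin (racemic at acetal carbon C6) | C1(c2ccccc2)Oc2cc(OCc3ccccc3)cc(OCc3ccccc3)c2Cc2cc(Br)cc(Br)c2O1 | intermediate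
7 | N-ethynyl-N-methylmethanesulfonamide | C#CN(C)S(C)(=O)=O | starting material
8 | benzylidene[3,5-bis(benzyloxy)-2-(3,5-dibromo-2-hydroxybenzyl)phenyl]oxonium (aryl oxocarbenium ion, counter-ion the chiral phosphoramidate) | C(=[O+]c1cc(OCc2ccccc2)cc(OCc2ccccc2)c1Cc1cc(Br)cc(Br)c1O)c1ccccc1 | intermediate
9 | (S)-keteniminium ion, ArO–CH(Ph)–CH=C=N+(Me)SO2Me with Ar the aryl group of 8 | C[N+](=C=C[C@@H](c1ccccc1)Oc1cc(OCc2ccccc2)cc(OCc2ccccc2)c1Cc1cc(Br)cc(Br)c1O)S(C)(=O)=O | intermediate
10 | N-[(2S)-5,7-bis(benzyloxy)-8-(3,5-dibromo-2-hydroxybenzyl)-2-phenyl-2H-chromen-4-yl]-N-methylmethanesulfonamide | CN(C1=C[C@@H](c2ccccc2)Oc2c(Cc3cc(Br)cc(Br)c3O)c(OCc3ccccc3)cc(OCc3ccccc3)c21)S(C)(=O)=O | intermediate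
11 | (2S)-5,7-bis(benzyloxy)-8-(3,5-dibromo-2-hydroxybenzyl)-2-phenylchroman-4-one | O=C1C[C@@H](c2ccccc2)Oc2c(Cc3cc(Br)cc(Br)c3O)c(OCc3ccccc3)cc(OCc3ccccc3)c21 | intermediate
12 | (2S)-5,7-dihydroxy-8-(2-hydroxybenzyl)-2-phenylchroman-4-one ((S)-chamanetin) | O=C1C[C@@H](c2ccccc2)Oc2c(Cc3ccccc3O)c(O)cc(O)c21 | intermediate
13 | [4-(benzyloxy)-3-formylphenyl]boronic acid | O=Cc1cc(B(O)O)ccc1OCc1ccccc1 | starting material
14 | [4-(benzyloxy)-3-(hydroxymethyl)phenyl]boronic acid | OCc1cc(B(O)O)ccc1OCc1ccccc1 | intermediate
15 | 1-(benzyloxy)-2-(bromomethyl)benzene (ring H) | BrCc1ccccc1OCc1ccccc1 | starting material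
16 | {2-(benzyloxy)-5-[2-(benzyloxy)benzyl]phenyl}methanol (rings H–G alcohol) | OCc1cc(Cc2ccccc2OCc2ccccc2)ccc1OCc1ccccc1 | intermediate
17 | 1-(benzyloxy)-4-[2-(benzyloxy)benzyl]-2-(bromomethyl)benzene (rings H–G bromide) | BrCc1cc(Cc2ccccc2OCc2ccccc2)ccc1OCc1ccccc1 | intermediate
18 | (2-(benzyloxy)-5-{2-(benzyloxy)-5-[2-(benzyloxy)benzyl]benzyl}phenyl)methanol (rings H–G–F alcohol) | OCc1cc(Cc2cc(Cc3ccccc3OCc3ccccc3)ccc2OCc2ccccc2)ccc1OCc1ccccc1 | intermediate
19 | 1-(benzyloxy)-4-{2-(benzyloxy)-5-[2-(benzyloxy)benzyl]benzyl}-2-(bromomethyl)benzene (rings H–G–F bromide) | BrCc1cc(Cc2cc(Cc3ccccc3OCc3ccccc3)ccc2OCc2ccccc2)ccc1OCc1ccccc1 | intermediate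
20 | 2-hydroxy-5-(4,4,5,5-tetramethyl-1,3,2-dioxaborolan-2-yl)benzaldehyde | O=Cc1cc(B2OC(C)(C)C(C)(C)O2)ccc1O | starting material
21 | 5-(2-(benzyloxy)-5-{2-(benzyloxy)-5-[2-(benzyloxy)benzyl]benzyl}benzyl)-2-hydroxybenzaldehyde (rings H–G–F–E aldehyde) | O=Cc1cc(Cc2cc(Cc3cc(Cc4ccccc4OCc4ccccc4)ccc3OCc3ccccc3)ccc2OCc2ccccc2)ccc1O | intermediate
22 | 4-(2-(benzyloxy)-5-{2-(benzyloxy)-5-[2-(benzyloxy)benzyl]benzyl}benzyl)-2-(hydroxymethyl)phenol (chain salicyl alcohol) | OCc1cc(Cc2cc(Cc3cc(Cc4ccccc4OCc4ccccc4)ccc3OCc3ccccc3)ccc2OCc2ccccc2)ccc1O | intermediate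
23 | 6-methylidene-4-(chain-benzyl)cyclohexa-2,4-dien-1-one (o-quinone methide from 22) | C=C1C=C(Cc2cc(Cc3cc(Cc4ccccc4OCc4ccccc4)ccc3OCc3ccccc3)ccc2OCc2ccccc2)C=CC1=O | intermediate
24 | tri-O-benzyl sarmentosumin C: (2S)-flavanone with 5,7-OH, 8-(2-hydroxybenzyl) and the C6 chain whose rings F, G and H are benzyl ethers | O=C1C[C@@H](c2ccccc2)Oc2c(Cc3ccccc3O)c(O)c(Cc3cc(Cc4cc(Cc5cc(Cc6ccccc6OCc6ccccc6)ccc5OCc5ccccc5)ccc4OCc4ccccc4)ccc3O)c(O)c21 | intermediate
25 | sarmentosumin C | O=C1C[C@@H](c2ccccc2)Oc2c(Cc3ccccc3O)c(O)c(Cc3cc(Cc4cc(Cc5cc(Cc6ccccc6O)ccc5O)ccc4O)ccc3O)c(O)c21 | target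

**Count and risks**

Total step count: 13. Longest linear sequence: 9 steps (steps 5 to 11, then 12 and 13).

Steps most likely to fail:

1. Step 3. The acid may protonate the ynamide instead of the acetal, the oxocarbenium ion may be intercepted by a second ring A, or facial selectivity in the ion pair may be poor. The fallback sets out from bisphenol 4 and builds ring C by known chemistry. Friedel–Crafts C-acetylation at the only carbon ortho to the free ring A hydroxyl (Ac2O, BF3·OEt2, then brief K2CO3/MeOH to cleave any aryl acetate) gives 1-[4,6-bis(benzyloxy)-3-(3,5-dibromo-2-hydroxybenzyl)-2-hydroxyphenyl]ethanone F1. Claisen condensation with ethyl formate (NaH, THF) and acid-mediated cyclodehydration (HCl, AcOH) gives 5,7-bis(benzyloxy)-8-(3,5-dibromo-2-hydroxybenzyl)-4H-chromen-4-one F2. Asymmetric conjugate addition of phenylboronic acid under divalent palladium catalysis (Pd(OCOCF3)2, chiral tert-butyl pyridine-oxazoline ligand of the series that gives 2S, NH4PF6, H2O, ClCH2CH2Cl, 60 °C), which leaves aryl bromides alone, comes back to the route at flavanone 11.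

2. Step 12. Self-condensation of the salicyl alcohol through its own o-quinone methide, alkylation at ring D, or epimerisation at C2 by ring opening on heating with ZnCl2 may erode the union. The fallback sets out from bromide 19 and replaces the o-quinone methide by a benzylic cation generated at room temperature. A third coupling of 19 with boronic acid 14 under the conditions of step 8 gives the fully benzylated tetramer alcohol (2-(benzyloxy)-5-(2-(benzyloxy)-5-{2-(benzyloxy)-5-[2-(benzyloxy)benzyl]benzyl}benzyl)phenyl)methanol F3. F3 alkylates C6 of 12 under BF3·OEt2 in dioxane at room temperature (Friedel–Crafts benzylation by a 2-alkoxybenzyl cation, the type of acid-mediated C-alkylation known for 5,7-dihydroxyflavanones with allylic alcohols) to give tetra-O-benzyl sarmentosumin C F4. Hydrogenolysis as in step 13 comes back to the route at target 25.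

3. Step 1. Alkylation para to the hydroxyl or twofold alkylation of ring A may compete with the wanted ortho attack. The fallback sets out from phenol 1 and addresses the ortho carbon through the magnesium phenoxide. The bromomagnesium salt of 1 (EtMgBr, toluene) is condensed with commercial 3,5-dibromo-2-hydroxybenzaldehyde in a chelation-controlled, ortho-specific hydroxyalkylation to give [2,4-bis(benzyloxy)-6-hydroxyphenyl](3,5-dibromo-2-hydroxyphenyl)methanol F5. Ionic reduction of this doubly benzylic alcohol (Et3SiH, CF3CO2H, CH2Cl2, 0 °C) comes back to the route at 4.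

Further compounds
F1 | step 3 | 1-[4,6-bis(benzyloxy)-3-(3,5-dibromo-2-hydroxybenzyl)-2-hydroxyphenyl]ethanone | CC(=O)c1c(O)c(Cc2cc(Br)cc(Br)c2O)c(OCc2ccccc2)cc1OCc1ccccc1
F2 | step 3 | 5,7-bis(benzyloxy)-8-(3,5-dibromo-2-hydroxybenzyl)-4H-chromen-4-one | O=c1ccoc2c(Cc3cc(Br)cc(Br)c3O)c(OCc3ccccc3)cc(OCc3ccccc3)c12
F3 | step 12 | (2-(benzyloxy)-5-(2-(benzyloxy)-5-{2-(benzyloxy)-5-[2-(benzyloxy)benzyl]benzyl}benzyl)phenyl)methanol | OCc1cc(Cc2cc(Cc3cc(Cc4ccccc4OCc4ccccc4)ccc3OCc3ccccc3)ccc2OCc2ccccc2)ccc1OCc1ccccc1
F4 | step 12 | tetra-O-benzyl sarmentosumin C (benzyl ethers on rings E, F, G and H) | O=C1C[C@@H](c2ccccc2)Oc2c(Cc3ccccc3O)c(O)c(Cc3cc(Cc4cc(Cc5cc(Cc6ccccc6OCc6ccccc6)ccc5OCc5ccccc5)ccc4OCc4ccccc4)ccc3OCc3ccccc3)c(O)c21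
F5 | step 1 | [2,4-bis(benzyloxy)-6-hydroxyphenyl](3,5-dibromo-2-hydroxyphenyl)methanol (racemic) | OC(c1cc(Br)cc(Br)c1O)c1c(O)cc(OCc2ccccc2)cc1OCc1ccccc1
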